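## Retrosynthetic overview

1. Feature: in the γ-lactone ring (O1, C2=O, C3, C4, C5), stereocentre C4 carries two CH2 arms, ring carbon C5 (bound to O1) and the benzylic CH2. Written as two CH2–O groups sharing one oxygen, they are the enantiotopic ring carbons of a 3-substituted oxetane on C3, geminal to carboxyl carbon C2.
2. Late disconnections: the phenol O–MOM bond, then the benzylic CH2–aryl bond (primary tosylate + 3,4,5-trimethoxyphenyl cuprate), back to the E-arylidene 4-(hydroxymethyl) lactone.
3. Key disconnection: O1–C5, back to the achiral (E)-2-(oxetan-3-yl)cinnamic acid. A chiral phosphoric acid lets the carboxyl oxygen open one of the two oxetane CH2 groups.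
4. The acid comes from methyl 2-(oxetan-3-yl)acetate (oxetan-3-one, HWE, hydrogenation) and MOM-syringaldehyde by aldol addition, E1cB elimination and saponification.
5. Ring order: both arenes and the oxetane are bought. The lactone is the only ring made, and it is made from the oxetane in the key step.

Key step: step 7

Assumption: the sense of induction of the catalyst on this new substrate cannot be derived safely. Both antipodes of TRIP are commercial, and the one that gives the drawn alcohol, as judged from the first run, is meant below.

## Route

Step 1
Reactants: 1 syringaldehyde (4-hydroxy-3,5-dimethoxybenzaldehyde)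
Product: 2 3,5-dimethoxy-4-(methoxymethoxy)benzaldehyde
Conditions: MOMCl, i-Pr2NEt, CH2Cl2, 0 °C → rt
Reagents that add atoms: chloromethyl methyl ether, COCCl
Why: O-alkylation of the acidic phenol (MOM protection) gives an acetal that should withstand LDA, hydroxide, the phosphoric acid and the cuprate and is removed by dilute acid at the end.

Step 2
Reactants: 3 oxetan-3-one; 4 trimethyl phosphonoacetate
Product: 6 methyl 2-(oxetan-3-ylidene)acetate, via sodium phosphonate carbanion 5 (not isolated)
Conditions: 4, NaH, THF, 0 °C; then 3, 0 °C → rt
Reagents that add atoms: sodium hydride, [Na+].[H-] (its sodium stays only in intermediate 5)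
Why: Horner–Wadsworth–Emmons olefination of a strained, unhindered and very electrophilic ketone, whose symmetry removes any question of alkene geometry.

Step 3
Reactants: 6 methyl 2-(oxetan-3-ylidene)acetate
Product: 7 methyl 2-(oxetan-3-yl)acetate
Conditions: H2 (1 atm), 10% Pd/C, EtOAc, rt
Reagents that add atoms: none
Why: Heterogeneous catalytic hydrogenation of the strained exocyclic enoate, under which unactivated oxetane C–O bonds are not hydrogenolysed.

Step 4
Reactants: 7 methyl 2-(oxetan-3-yl)acetate; 2 3,5-dimethoxy-4-(methoxymethoxy)benzaldehyde
Product: 9 methyl 3-[3,5-dimethoxy-4-(methoxymethoxy)phenyl]-3-hydroxy-2-(oxetan-3-yl)propanoate (racemic syn/anti mixture), via lithium enolate 8 (not isolated)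
Conditions: 7, LDA, THF, −78 °C; then 2, −78 °C; AcOH quench at −78 °C
Reagents that add atoms: lithium diisopropylamide, [Li+].CC(C)[N-]C(C)C (its lithium stays only in intermediate 8)
Why: Directed aldol addition of a preformed lithium ester enolate to a non-enolisable aldehyde; the oxetane C–O bond is γ to the carbanion and is not expelled at −78 °C, and both new stereocentres are removed again in step 5, so no control is needed.

Step 5
Reactants: 9 aldol adduct
Product: 11 methyl (E)-3-[3,5-dimethoxy-4-(methoxymethoxy)phenyl]-2-(oxetan-3-yl)acrylate (aryl trans to CO2Me), via benzylic mesylate 10 (not isolated)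
Conditions: MsCl, Et3N, CH2Cl2, 0 °C; then DBU, 0 °C → rt; chromatography
Reagents that add atoms: methanesulfonyl chloride, CS(=O)(=O)Cl (its CH3SO2 group stays only in intermediate 10)
Why: Mesylation followed by E1cB elimination, in which both diastereomers converge through the ester enolate on the more stable E-cinnamate, as is usual for α-alkyl cinnamates, and any Z isomer is removed by chromatography.

Step 6
Reactants: 11 methyl (E)-enoate
Product: 13 (E)-3-[3,5-dimethoxy-4-(methoxymethoxy)phenyl]-2-(oxetan-3-yl)acrylic acid, via lithium carboxylate 12 (not isolated)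
Conditions: LiOH·H2O, THF–MeOH–H2O, rt → 40 °C; then EtOAc, cold 1 M KHSO4 to pH 4, 0 °C; concentrate below 20 °C, use the same day
Reagents that add atoms: lithium hydroxide, [Li+].[OH-] (oxygen of the new carboxyl OH; lithium only in intermediate 12)
Why: BAc2 saponification, in which hydroxide leaves the oxetane alone and carboxylate 12 has no proton to activate it; the free acid is released cold into the organic layer and not stored, because oxetane carboxylic acids isomerise slowly on standing.

Step 7
Reactants: 13 (E)-2-(oxetan-3-yl)acrylic acid (achiral)
Product: 14 (S,E)-3-[3,5-dimethoxy-4-(methoxymethoxy)benzylidene]-4-(hydroxymethyl)dihydrofuran-2(3H)-one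
Conditions: TRIP (10 mol %, enantiomer giving (S,E)-14), dry toluene (0.02 M), −20 → 0 °C
Reagents that add atoms: none
Why: Proposed new method: the phosphoric acid and the carboxyl group of 13 should pair through two hydrogen bonds; within this pair the catalyst proton goes to the oxetane oxygen while the carboxyl oxygen attacks one ring CH2 from the rear in an SN2 step driven by release of about 25 kcal/mol of four-ring strain, so that O1–C5 forms and the former oxetane oxygen ends as the CH2OH group on C4. The closest known reaction types are the chiral phosphoric acid or (salen)Co(III) catalysed intramolecular desymmetrisation of 3-substituted oxetanes by tethered O–H nucleophiles, the phosphoric acid catalysed opening of meso-epoxides by carboxylic acids through an acid–acid heterodimer, and the uncatalysed isomerisation of oxetane carboxylic acids to lactones; new here are the carboxylic acid as internal nucleophile in the enantioselective version and the sp2 tether. The single ring closes in the 5-exo-tet mode, the breaking C–O bond lying outside the new five-membered ring. C4 is the only new stereocentre, and its configuration follows from which of the two enantiotopic CH2 groups is attacked, a choice made by the 3,3′-aryl pocket of the catalyst. The substrate supports this group selection: allylic strain with the cis aryl group turns the oxetane C–H into the alkene plane, so the two CH2 groups lie on opposite faces of a flat, rigid cinnamic acid and the catalyst, anchored at the carboxyl group, only has to tell two faces apart. The racemic background should need a second molecule of 13 as proton source and is held back by dilution and low temperature, the alkene takes no part so that E is kept, and the aryl MOM acetal should survive a phosphoric acid in dry toluene.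

Step 8
Reactants: 14 (S,E)-4-(hydroxymethyl) lactone
Product: 15 [(R,E)-4-[3,5-dimethoxy-4-(methoxymethoxy)benzylidene]-5-oxotetrahydrofuran-3-yl]methyl 4-methylbenzenesulfonate
Conditions: TsCl, pyridine, CH2Cl2, 0 °C → rt
Reagents that add atoms: p-toluenesulfonyl chloride, Cc1ccc(cc1)S(=O)(=O)Cl
Why: Standard sulfonylation of a primary alcohol that touches no bond at C4 (the descriptor becomes R only through CIP ranking), done at once because the capped oxygen can no longer exchange the acyl group between the two CH2O arms, a degenerate shift that would racemise 14; a sulfonate is preferred to an iodide because it meets cuprates in a two-electron SN2 step and avoids a primary radical homoallylic to the styrene-type alkene.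

Step 9
Reactants: 15 (R,E)-tosylate; 16 5-bromo-1,2,3-trimethoxybenzene
Product: 19 (R,E)-3-[3,5-dimethoxy-4-(methoxymethoxy)benzylidene]-4-(3,4,5-trimethoxybenzyl)dihydrofuran-2(3H)-one, via aryllithium 17 (not isolated), via lithium diarylcuprate 18 (not isolated)
Conditions: 16, t-BuLi (2 equiv per Br), Et2O, −78 °C; CuI (0.5 equiv per ArLi), −30 °C; then 15, Et2O–THF, −30 → 0 °C; aq NH4Cl
Reagents that add atoms: tert-butyllithium, [Li]C(C)(C)C (lithium only in 17 and 18); copper(I) iodide, [Cu]I (copper only in 18)
Why: Bromine–lithium exchange, transmetallation to the Gilman diarylcuprate and SN2 displacement of a primary tosylate, a known coupling that tolerates γ-lactones; the trisubstituted, electron-rich β-aryl enoate is a poor acceptor for a diarylcuprate without Lewis acid, the reagent is weakly basic so the C4–H should stay in place, and C4 keeps its configuration because only the exocyclic CH2–O bond is exchanged.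

Step 10
Reactants: 19 MOM-protected lactone
Product: 20 (R,E)-3-(4-hydroxy-3,5-dimethoxybenzylidene)-4-(3,4,5-trimethoxybenzyl)dihydrofuran-2(3H)-one (target)
Conditions: 2 M aq HCl, THF, rt → 40 °C
Reagents that add atoms: none
Why: Acid-catalysed acetal hydrolysis of the aryl MOM ether, mild enough to leave the lactone, the E-alkene, the methyl ethers and the C4–H untouched.

## Compound list

1 | syringaldehyde | COc1cc(C=O)cc(OC)c1O | starting material
2 | 3,5-dimethoxy-4-(methoxymethoxy)benzaldehyde | COCOc1c(OC)cc(C=O)cc1OC | intermediate
3 | oxetan-3-one | O=C1COC1 | starting material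
4 | trimethyl phosphonoacetate | COC(=O)CP(=O)(OC)OC | starting material
5 | sodium salt of trimethyl phosphonoacetate (carbanion, not isolated) | [Na+].COC(=O)[CH-]P(=O)(OC)OC | intermediate
6 | methyl 2-(oxetan-3-ylidene)acetate | COC(=O)C=C1COC1 | intermediate
7 | methyl 2-(oxetan-3-yl)acetate | COC(=O)CC1COC1 | intermediate
8 | lithium enolate of 7 (not isolated) | [Li+].COC([O-])=CC1COC1 | intermediate
9 | methyl 3-[3,5-dimethoxy-4-(methoxymethoxy)phenyl]-3-hydroxy-2-(oxetan-3-yl)propanoate, racemic syn/anti mixture | COCOc1c(OC)cc(C(O)C(C(=O)OC)C2COC2)cc1OC | intermediate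
10 | 3-methanesulfonate of 9 (not isolated) | COCOc1c(OC)cc(C(OS(C)(=O)=O)C(C(=O)OC)C2COC2)cc1OC | intermediate
11 | methyl (E)-3-[3,5-dimethoxy-4-(methoxymethoxy)phenyl]-2-(oxetan-3-yl)acrylate | COCOc1c(OC)cc(/C=C(/C(=O)OC)C2COC2)cc1OC | intermediate
12 | lithium (E)-3-[3,5-dimethoxy-4-(methoxymethoxy)phenyl]-2-(oxetan-3-yl)acrylate (not isolated) | [Li+].COCOc1c(OC)cc(/C=C(/C(=O)[O-])C2COC2)cc1OC | intermediate
13 | (E)-3-[3,5-dimethoxy-4-(methoxymethoxy)phenyl]-2-(oxetan-3-yl)acrylic acid | COCOc1c(OC)cc(/C=C(/C(=O)O)C2COC2)cc1OC | intermediate
14 | (S,E)-3-[3,5-dimethoxy-4-(methoxymethoxy)benzylidene]-4-(hydroxymethyl)dihydrofuran-2(3H)-one | COCOc1c(OC)cc(/C=C2/C(=O)OC[C@@H]2CO)cc1OC | intermediate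
15 | (R,E)-tosylate of 14 | COCOc1c(OC)cc(/C=C2/C(=O)OC[C@@H]2COS(=O)(=O)c3ccc(C)cc3)cc1OC | intermediate
16 | 5-bromo-1,2,3-trimethoxybenzene | COc1cc(Br)cc(OC)c1OC | starting material
17 | 3,4,5-trimethoxyphenyllithium (not isolated) | [Li]c1cc(OC)c(OC)c(OC)c1 | intermediate
18 | lithium bis(3,4,5-trimethoxyphenyl)cuprate (not isolated) | [Li+].COc1cc([Cu-]c2cc(OC)c(OC)c(OC)c2)cc(OC)c1OC | intermediate
19 | (R,E)-3-[3,5-dimethoxy-4-(methoxymethoxy)benzylidene]-4-(3,4,5-trimethoxybenzyl)dihydrofuran-2(3H)-one | COCOc1c(OC)cc(/C=C2/C(=O)OC[C@@H]2Cc3cc(OC)c(OC)c(OC)c3)cc1OC | intermediate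
20 | (R,E)-3-(4-hydroxy-3,5-dimethoxybenzylidene)-4-(3,4,5-trimethoxybenzyl)dihydrofuran-2(3H)-one | COc1cc(/C=C2/C(=O)OC[C@@H]2Cc2cc(OC)c(OC)c(OC)c2)cc(OC)c1O | target

## Step count and risks

Total step count: 10.
Longest linear sequence: 9 steps (3 → 20, steps 2–10). Step 1 is a one-step side branch.

**Risk 1, step 7 (Proposed new method).** Three processes may spoil the step:
- Selection between the enantiotopic CH2 groups may be poor because the self-catalysed opening competes.
- Turnover may be slow because substrate and product tie up the catalyst by hydrogen bonding.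
- Enantiopurity may erode through acyl shift between the two CH2O arms.

The fallback sets out from ester 11 and comes back at tosylate 15, using only known reaction types. DIBAL-H (CH2Cl2, −78 °C) reduces 11 to (E)-3-[3,5-dimethoxy-4-(methoxymethoxy)phenyl]-2-(oxetan-3-yl)prop-2-en-1-ol F1. A chiral (salen)Co(III) catalyst in MeCN at rt then effects the established enantioselective opening of a 3-substituted oxetane by a primary alcohol on a two-carbon tether. The catalyst antipode is chosen as in the assumption above, and the product is the (S,E)-3-arylidene-4-(hydroxymethyl)tetrahydrofuran F2. TsCl in pyridine gives the (R,E)-tetrahydrofuran tosylate F3. Chromium(VI) oxidation (CrO3·3,5-dimethylpyrazole, CH2Cl2, −20 °C) of the C2 methylene, which is both allylic and next to the ring oxygen, raises it to the lactone carbonyl of 15.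

**Risk 2, step 9.** Three processes may spoil the step:
- The cuprate may remove the allylic, vinylogously acidic C4–H, leading to loss of sulfonate or racemisation.
- It may add in conjugate fashion to the arylidene lactone.
- Substitution at the β-branched carbon may be too slow.

The fallback reverses the polarity of the coupling. It sets out from tosylate 15 and comes back at 19. A Finkelstein exchange (NaI, acetone) gives the (R,E)-4-(iodomethyl) lactone F4. Activated zinc dust in DMF, kept cold so that any radical stage stays short, gives the alkylzinc iodide F5. Negishi coupling of F5 with aryl bromide 16 (Pd2(dba)3, SPhos, DMF–THF, rt → 40 °C) gives 19 under essentially non-basic conditions.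

**Risk 3, step 5.** Control of alkene geometry in the elimination may be poor, because allylic strain between the aryl and oxetanyl groups narrows the gap between the two isomers.

The fallback replaces elimination by a stereospecific cross-coupling. It sets out from aldehyde 2 and comes back at ester 11. Wittig olefination of 2 with methyl bromo(triphenylphosphoranylidene)acetate gives methyl (Z)-2-bromo-3-[3,5-dimethoxy-4-(methoxymethoxy)phenyl]acrylate F6 (aryl trans to CO2Me), purified as one isomer. 3-Iodooxetane and activated zinc in DMA give oxetan-3-ylzinc iodide F7. Negishi coupling of F6 with F7 (PdCl2(dppf), THF–DMA, rt → 50 °C) proceeds with retention at the vinyl carbon and should give 11 with the aryl group still trans to the ester.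

## Further compounds

F1 | step 7 | (E)-3-[3,5-dimethoxy-4-(methoxymethoxy)phenyl]-2-(oxetan-3-yl)prop-2-en-1-ol | COCOc1c(OC)cc(/C=C(/CO)C2COC2)cc1OC
F2 | step 7 | [(S,E)-4-[3,5-dimethoxy-4-(methoxymethoxy)benzylidene]tetrahydrofuran-3-yl]methanol | COCOc1c(OC)cc(/C=C2/COC[C@@H]2CO)cc1OC
F3 | step 7 | [(R,E)-4-[3,5-dimethoxy-4-(methoxymethoxy)benzylidene]tetrahydrofuran-3-yl]methyl 4-methylbenzenesulfonate | COCOc1c(OC)cc(/C=C2/COC[C@@H]2COS(=O)(=O)c3ccc(C)cc3)cc1OC
F4 | step 9 | (R,E)-3-[3,5-dimethoxy-4-(methoxymethoxy)benzylidene]-4-(iodomethyl)dihydrofuran-2(3H)-one | COCOc1c(OC)cc(/C=C2/C(=O)OC[C@@H]2CI)cc1OC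
F5 | step 9 | alkylzinc iodide from F4 | COCOc1c(OC)cc(/C=C2/C(=O)OC[C@@H]2C[Zn]I)cc1OC
F6 | step 5 | methyl (Z)-2-bromo-3-[3,5-dimethoxy-4-(methoxymethoxy)phenyl]acrylate | COCOc1c(OC)cc(/C=C(\Br)C(=O)OC)cc1OC
F7 | step 5 | oxetan-3-ylzinc iodide | I[Zn]C1COC1
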